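**Strategy.** The C40 polyene is cut at C10'–C11'. This bond lies beside the E-trisubstituted C9'=C10' alkene, which carries the C9' methyl and is conjugated through C7'=C8' with ring B. An alkene of this kind forms when methyl and a metal add to the same face of a terminal alkyne C9'≡C10'. One operation therefore installs the methyl group, the E geometry and the last chain bond: zirconium-catalysed methylalumination, then zinc- and palladium-mediated coupling with the C11' iodide of a ring A C26 polyene. The precursor is a ring B dienyne with O-2' silylated. Its 3'-hydroxyl, the later sulfate site, is left free and masked in the flask as an aluminium alkoxide. Both rings come from one (2R,3R)-trans-glycol series.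

Key step: step 14

Structure check: CIP analysis of the target gives 2R,3R,2'R,3'R, so both glycols are trans and the sulfate sits on O-3' of ring B. Carotenoid numbering is used for rings and chain from compound 15 onwards.

Assumption: sulfates 30 and 31 are written as hydrogen sulfates, the form of the target. They would be handled as pyridinium salts until a last cold exchange on an acid resin. All polyenes (20, 24, 29–31) are kept under argon in dim light.

**Step 1**
Reactants: 1 ketoisophorone
Product: 3 3,3,5-trimethyl-4-oxocyclohexa-1,5-dien-1-yl trifluoromethanesulfonate, via lithium dienolate 2 (not isolated)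
Conditions: LiN(SiMe3)2 (1.1 equiv), THF, -78 °C; PhNTf2 (1.1 equiv), -78 to 0 °C
Reagents that add atoms: N-phenylbis(trifluoromethanesulfonimide), O=S(=O)(N(c1ccccc1)S(=O)(=O)C(F)(F)F)C(F)(F)F
Why: Kinetic alpha'-deprotonation of the C4 enone carbonyl at C5H2 (the only enolisable position, since C1=O has no alpha hydrogen) and O-sulfonylation of the cross-conjugated dienolate is standard enol triflate formation.

**Step 2**
Reactants: 3 dienone triflate
Product: 4 2,6,6-trimethylcyclohexa-2,4-dien-1-one
Conditions: Pd(OAc)2 (3 mol %), PPh3 (6 mol %), HCO2H, Et3N, DMF, 50 °C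
Reagents that add atoms: none
Why: Palladium-catalysed formate hydrogenolysis of a vinyl triflate replaces C–OTf by C–H under near-neutral conditions, and the geminal methyl groups block aromatisation of the resulting cyclohexa-2,4-dienone.

**Step 3**
Reactants: 4 2,6,6-trimethylcyclohexa-2,4-dien-1-one
Product: 5 (4S,5R)-4,5-epoxy-2,6,6-trimethylcyclohex-2-en-1-one
Conditions: (S,S)-(salen)MnCl (5 mol %; salen = N,N'-bis(3,5-di-tert-butylsalicylidene)cyclohexane-1,2-diamine dianion), N-methylmorpholine N-oxide, mCPBA, CH2Cl2, -78 °C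
Reagents that add atoms: 3-chloroperoxybenzoic acid, O=C(OO)c1cccc(Cl)c1
Why: Jacobsen-Katsuki epoxidation: the cis-disubstituted, conjugated C4=C5 alkene next to a quaternary carbon has the substrate shape of a 2,2-dimethylchromene and is more electron-rich than the enone C2=C3 alkene, so it alone should be oxidised, and by that analogy the (S,S)-ligand should deliver oxygen to the face that sets C4 as S and C5 as R.

**Step 4**
Reactants: 5 epoxy enone
Product: 6 (4R,5R)-4,5-dihydroxy-2,6,6-trimethylcyclohex-2-en-1-one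
Conditions: HClO4 (cat.), THF/H2O, 0 °C
Reagents that add atoms: water, O
Why: Acid-catalysed anti hydrolysis of a vinyl epoxide: water attacks the allylic C4 with inversion and not the neopentyl C5, so C5 keeps R, C4 becomes R and the glycol is trans by mechanism.

**Step 5**
Reactants: 6 trans-diol enone
Product: 7 (4R,5R)-5-hydroxy-2,6,6-trimethyl-4-(triethylsilyloxy)cyclohex-2-en-1-one
Conditions: Et3SiCl (1.05 equiv), imidazole, CH2Cl2, -30 to 0 °C
Reagents that add atoms: chlorotriethylsilane, CC[Si](Cl)(CC)CC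
Why: Sterically controlled monosilylation: the allylic 4-OH should react well before the neopentyl 5-OH, which places the later sulfate oxygen (O-3 in carotenoid numbering) under the more labile silyl group.

**Step 6**
Reactants: 7 mono-TES ether
Product: 8 (4R,5R)-5-(tert-butyldimethylsilyloxy)-2,6,6-trimethyl-4-(triethylsilyloxy)cyclohex-2-en-1-one
Conditions: t-BuMe2SiOTf (1.3 equiv), 2,6-lutidine, CH2Cl2, -78 to 0 °C
Reagents that add atoms: tert-butyldimethylsilyl trifluoromethanesulfonate, CC(C)(C)[Si](C)(C)OS(=O)(=O)C(F)(F)F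
Why: A silyl triflate with a hindered pyridine base is the standard silylation of a hindered secondary alcohol, and the cold non-nucleophilic medium should leave the triethylsilyl ether and the beta-oxygenated ketone untouched.

**Step 7**
Reactants: 8 bis-silyl enone
Product: 10 (4R,5R)-5-(tert-butyldimethylsilyloxy)-2,6,6-trimethyl-4-(triethylsilyloxy)cyclohex-1-en-1-yl trifluoromethanesulfonate, via lithium enolate 9 (not isolated)
Conditions: LiBH(s-Bu)3 (1.1 equiv), THF, -78 °C; N-(5-chloropyridin-2-yl)bis(trifluoromethanesulfonimide), -78 to 0 °C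
Reagents that add atoms: N-(5-chloropyridin-2-yl)bis(trifluoromethanesulfonimide), O=S(=O)(N(c1ccc(Cl)cn1)S(=O)(=O)C(F)(F)F)C(F)(F)F
Why: Conjugate hydride addition of the bulky borohydride to an enone whose carbonyl is shielded by the geminal methyls and whose beta carbon carries only hydrogen gives the tetrasubstituted enolate regiospecifically, and O-triflation in the same flask (reductive enolate trapping) creates no new stereocentre.

**Step 8**
Reactants: 11 1,4-bis(trimethylsilyl)buta-1,3-diyne
Product: 13 buta-1,3-diyn-1-yl(trimethyl)silane, via lithium diynide 12 (not isolated)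
Conditions: MeLi·LiBr (1.0 equiv), Et2O, 23 °C; aq. NH4Cl; kept as a concentrated ethereal solution
Reagents that add atoms: none
Why: Nucleophilic C–Si cleavage by methyllithium removes one silyl group of the symmetrical diyne, the anionic diynide resists a second attack, and protonation gives the monoprotected diyne.

**Step 9**
Reactants: 13 buta-1,3-diyn-1-yl(trimethyl)silane
Product: 14 (E)-trimethyl[4-(4,4,5,5-tetramethyl-1,3,2-dioxaborolan-2-yl)but-3-en-1-yn-1-yl]silane
Conditions: pinacolborane (1.05 equiv), Cp2Zr(H)Cl (10 mol %), Et3N (10 mol %), CH2Cl2, 23 °C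
Reagents that add atoms: pinacolborane, [H]B1OC(C)(C)C(C)(C)O1
Why: Zirconocene-hydride-catalysed hydroboration adds H–B syn to the terminal alkyne with boron at the CH end and leaves the silyl-capped alkyne alone, giving the E-alkenylboronate.

**Step 10**
Reactants: 10 ring enol triflate; 14 enynyl boronate
Product: 16 (4R,5R)-2-[(1E)-but-1-en-3-yn-1-yl]-4-(tert-butyldimethylsilyloxy)-1,3,3-trimethyl-5-(triethylsilyloxy)cyclohex-1-ene (ring A dienyne), via silylated dienyne 15 (not isolated)
Conditions: Pd(OAc)2 (5 mol %), 2-dicyclohexylphosphino-2',6'-dimethoxybiphenyl (SPhos, 10 mol %), K3PO4, THF/H2O, 45 °C; then MeOH, K2CO3, 23 °C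
Reagents that add atoms: none
Why: Suzuki-Miyaura coupling of the hindered enol triflate, helped by the bulky electron-rich biarylphosphine, forms C6–C7 with retention of the E-alkene, and carbonate-catalysed methanolysis of the alkynyl C–Si bond in the same flask should spare both silyl ethers.

**Step 11**
Reactants: 16 ring A dienyne
Product: 17 (1R,6R)-4-[(1E)-but-1-en-3-yn-1-yl]-6-(tert-butyldimethylsilyloxy)-3,5,5-trimethylcyclohex-3-en-1-ol (ring B dienyne)
Conditions: pyridinium p-toluenesulfonate (cat.), MeOH/CH2Cl2, 0 °C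
Reagents that add atoms: none
Why: Mild acid-catalysed methanolysis distinguishes the unhindered triethylsilyl ether from the neopentyl tert-butyldimethylsilyl ether both by silicon size and by carbinol hindrance, and the acidic medium excludes a base-induced 1,2-silyl shift.

**Step 12**
Reactants: 18 (2E,4E,6E)-2,7-dimethylocta-2,4,6-trienedial; 19 iodoform
Product: 20 (1E,3E,5E,7E,9E)-1,10-diiodo-3,8-dimethyldeca-1,3,5,7,9-pentaene
Conditions: CrCl2 (16 equiv), CHI3 (5 equiv), THF, 0 °C, dark; used at once
Reagents that add atoms: iodoform, IC(I)I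
Why: Twofold Takai olefination: the geminal dichromium reagent made from CHI3 adds to each enal and eliminates to the E-iodoalkene, which adds C11 and C11'.

**Step 13**
Reactants: 16 ring A dienyne; 20 C12 diiodide; 21 trimethylaluminium
Product: 24 all-E-(2R,3R)-2-(tert-butyldimethylsilyloxy)-3-(triethylsilyloxy)-11'-iodo-11'-apo-beta-carotene (ring A C26 polyenyl iodide), via ring A alkenylalane 22 (not isolated), via ring A alkenylzinc chloride 23 (not isolated)
Conditions: Me3Al (2 equiv), Cp2ZrCl2 (0.3 equiv), ClCH2CH2Cl, 23 °C; volatiles removed in vacuo; THF, ZnCl2 (1 equiv); slow addition to 20 (3 equiv), Pd(PPh3)4 (5 mol %), THF, 0 to 23 °C, dark; surplus 20 recovered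
Reagents that add atoms: trimethylaluminium, C[Al](C)C
Why: Zirconium-catalysed methylalumination (syn, methyl to C9) followed by Negishi alkenyl-alkenyl coupling with retention forms C9–CH3 and C10–C11, and a threefold excess of the symmetrical diiodide together with slow addition of the organometal favours monocoupling.

**Step 14**
Reactants: 17 ring B dienyne; 21 trimethylaluminium; 24 ring A C26 polyenyl iodide
Product: 29 all-E-(2R,3R,2'R,3'R)-2,2'-bis(tert-butyldimethylsilyloxy)-3-(triethylsilyloxy)-beta,beta-caroten-3'-ol, via ring B aluminium alkoxide 25 (not isolated), via ring B alkenylalane 26 (not isolated), via ring B alkenylzinc chloride 27 (not isolated), via C40 aluminium alkoxide 28 (not isolated)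
Conditions: Me3Al (3 equiv), Cp2ZrCl2 (0.3 equiv), ClCH2CH2Cl, 0 to 23 °C; volatiles removed in vacuo; THF, ZnCl2 (1 equiv), 24 (0.8 equiv), Pd(PPh3)4 (5 mol %), 23 °C, dark; aq. potassium sodium tartrate
Reagents that add atoms: trimethylaluminium, C[Al](C)C
Why: The first equivalent of Me3Al turns the 3'-OH into its dimethylaluminium alkoxide with loss of methane; the methylzirconocene species formed from Cp2ZrCl2 and Me3Al then adds methyl and metal syn across C9'≡C10', methyl to the internal C9' and metal to the terminal C10', and zirconium-to-aluminium exchange gives the (E)-alkenylalane. After removal of surplus Me3Al, ZnCl2 relays the alkenyl group to palladium, which as zerovalent palladium has inserted into the C11'–I bond of 24, and reductive elimination forms C10'–C11' with retention at both alkenes. The closest known reaction type is zirconium-catalysed methylalumination of a conjugated terminal enyne followed by Negishi alkenyl-alkenyl coupling, a sequence established on ionone-derived dienynes for polyene chain building, and alkynols are known to pass through it as aluminium alkoxides. No ring is closed and no stereocentre is created, and the four carbinol centres are spectators. The step needs regioselectivity (secured by the terminal alkyne, whose unhindered CH end takes the metal), chemoselectivity (the tetrasubstituted C5'=C6' and the disubstituted C7'=C8' alkenes do not carbometalate, and sp2 carbon passes to zinc and palladium much faster than methyl) and geometric fidelity (syn addition plus stereoretentive coupling at room temperature in the dark, with the C11'=C12' geometry inherited from the Takai step).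

**Step 15**
Reactants: 29 C40 3'-alcohol
Product: 30 all-E-(2R,3R,2'R,3'R)-2,2'-bis(tert-butyldimethylsilyloxy)-3-(triethylsilyloxy)-beta,beta-caroten-3'-yl hydrogen sulfate
Conditions: SO3·pyridine (5 equiv), pyridine, 23 °C, dark
Reagents that add atoms: sulfur trioxide pyridine complex, [O-]S(=O)(=O)[n+]1ccccc1
Why: O-sulfonation by the mild SO3–amine complex should take place at the single free secondary hydroxyl, while triethylsilyl and tert-butyldimethylsilyl ethers and the polyene are inert in pyridine.

**Step 16**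
Reactants: 30 silylated sulfate
Product: 31 target CNP0229621.3 (all-E-(2R,3R,2'R,3'R)-2,3,2'-trihydroxy-beta,beta-caroten-3'-yl hydrogen sulfate)
Conditions: HF·pyridine, pyridine, THF, 0 to 23 °C, dark; reversed-phase chromatography; acid-form sulfonic resin, MeOH, 0 °C
Reagents that add atoms: none
Why: Fluoride-driven Si–O cleavage in a buffered, weakly acidic medium should remove the triethylsilyl and both hindered tert-butyldimethylsilyl groups, a sulfate monoester is stable to it, and no free alkoxide arises next to the trans-sulfate, so epoxide closure is avoided.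

**Compound list**
1 | ketoisophorone (2,6,6-trimethylcyclohex-2-ene-1,4-dione) | CC1=CC(=O)CC(C)(C)C1=O | starting material
2 | lithium 3,3,5-trimethyl-4-oxocyclohexa-1,5-dien-1-olate | CC1=CC([O-])=CC(C)(C)C1=O.[Li+] | intermediate
3 | 3,3,5-trimethyl-4-oxocyclohexa-1,5-dien-1-yl trifluoromethanesulfonate | CC1=CC(OS(=O)(=O)C(F)(F)F)=CC(C)(C)C1=O | intermediate
4 | 2,6,6-trimethylcyclohexa-2,4-dien-1-one | CC1=CC=CC(C)(C)C1=O | intermediate
5 | (4S,5R)-4,5-epoxy-2,6,6-trimethylcyclohex-2-en-1-one | CC1=C[C@@H]2O[C@@H]2C(C)(C)C1=O | intermediate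
6 | (4R,5R)-4,5-dihydroxy-2,6,6-trimethylcyclohex-2-en-1-one | CC1=C[C@@H](O)[C@H](O)C(C)(C)C1=O | intermediate
7 | (4R,5R)-5-hydroxy-2,6,6-trimethyl-4-(triethylsilyloxy)cyclohex-2-en-1-one | CC1=C[C@@H](O[Si](CC)(CC)CC)[C@H](O)C(C)(C)C1=O | intermediate
8 | (4R,5R)-5-(tert-butyldimethylsilyloxy)-2,6,6-trimethyl-4-(triethylsilyloxy)cyclohex-2-en-1-one | CC1=C[C@@H](O[Si](CC)(CC)CC)[C@H](O[Si](C)(C)C(C)(C)C)C(C)(C)C1=O | intermediate
9 | lithium (4R,5R)-5-(tert-butyldimethylsilyloxy)-2,6,6-trimethyl-4-(triethylsilyloxy)cyclohex-1-en-1-olate | CC1=C([O-])C(C)(C)[C@@H](O[Si](C)(C)C(C)(C)C)[C@H](O[Si](CC)(CC)CC)C1.[Li+] | intermediate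
10 | (4R,5R)-5-(tert-butyldimethylsilyloxy)-2,6,6-trimethyl-4-(triethylsilyloxy)cyclohex-1-en-1-yl trifluoromethanesulfonate | CC1=C(OS(=O)(=O)C(F)(F)F)C(C)(C)[C@@H](O[Si](C)(C)C(C)(C)C)[C@H](O[Si](CC)(CC)CC)C1 | intermediate
11 | 1,4-bis(trimethylsilyl)buta-1,3-diyne | C[Si](C)(C)C#CC#C[Si](C)(C)C | starting material
12 | lithium 4-(trimethylsilyl)buta-1,3-diyn-1-ide | [Li]C#CC#C[Si](C)(C)C | intermediate
13 | buta-1,3-diyn-1-yl(trimethyl)silane | C#CC#C[Si](C)(C)C | intermediate
14 | (E)-trimethyl[4-(4,4,5,5-tetramethyl-1,3,2-dioxaborolan-2-yl)but-3-en-1-yn-1-yl]silane | C[Si](C)(C)C#C/C=C/B1OC(C)(C)C(C)(C)O1 | intermediate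
15 | C-trimethylsilyl derivative of 16 (2-O-TBS, 3-O-TES ring, E-C7=C8, C9≡C10–SiMe3) | CC1=C(/C=C/C#C[Si](C)(C)C)C(C)(C)[C@@H](O[Si](C)(C)C(C)(C)C)[C@H](O[Si](CC)(CC)CC)C1 | intermediate
16 | ring A dienyne, (4R,5R)-2-[(1E)-but-1-en-3-yn-1-yl]-4-(tert-butyldimethylsilyloxy)-1,3,3-trimethyl-5-(triethylsilyloxy)cyclohex-1-ene | C#C/C=C/C1=C(C)C[C@@H](O[Si](CC)(CC)CC)[C@H](O[Si](C)(C)C(C)(C)C)C1(C)C | intermediate
17 | ring B dienyne, (1R,6R)-4-[(1E)-but-1-en-3-yn-1-yl]-6-(tert-butyldimethylsilyloxy)-3,5,5-trimethylcyclohex-3-en-1-ol | C#C/C=C/C1=C(C)C[C@@H](O)[C@H](O[Si](C)(C)C(C)(C)C)C1(C)C | intermediate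
18 | (2E,4E,6E)-2,7-dimethylocta-2,4,6-trienedial | O=C/C(C)=C/C=C/C=C(C)/C=O | starting material
19 | iodoform | IC(I)I | starting material
20 | (1E,3E,5E,7E,9E)-1,10-diiodo-3,8-dimethyldeca-1,3,5,7,9-pentaene | I/C=C/C(C)=C/C=C/C=C(C)/C=C/I | intermediate
21 | trimethylaluminium | C[Al](C)C | starting material
22 | ring A (E)-alkenyl(dimethyl)alane (Al on C10, methyl on C9) | C[Al](C)/C=C(C)/C=C/C1=C(C)C[C@@H](O[Si](CC)(CC)CC)[C@H](O[Si](C)(C)C(C)(C)C)C1(C)C | intermediate
23 | ring A (E)-alkenylzinc chloride | Cl[Zn]/C=C(C)/C=C/C1=C(C)C[C@@H](O[Si](CC)(CC)CC)[C@H](O[Si](C)(C)C(C)(C)C)C1(C)C | intermediate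
24 | ring A C26 polyenyl iodide, all-E-(2R,3R)-2-(tert-butyldimethylsilyloxy)-3-(triethylsilyloxy)-11'-iodo-11'-apo-beta-carotene | CC1=C(/C=C/C(C)=C/C=C/C(C)=C/C=C/C=C(C)/C=C/I)C(C)(C)[C@@H](O[Si](C)(C)C(C)(C)C)[C@H](O[Si](CC)(CC)CC)C1 | intermediate
25 | dimethylaluminium 3'-alkoxide of 17 | C#C/C=C/C1=C(C)C[C@@H](O[Al](C)C)[C@H](O[Si](C)(C)C(C)(C)C)C1(C)C | intermediate
26 | ring B (E)-alkenyl(dimethyl)alane, O-3' as dimethylaluminium alkoxide | C[Al](C)/C=C(C)/C=C/C1=C(C)C[C@@H](O[Al](C)C)[C@H](O[Si](C)(C)C(C)(C)C)C1(C)C | intermediate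
27 | ring B (E)-alkenylzinc chloride, O-3' as dimethylaluminium alkoxide | Cl[Zn]/C=C(C)/C=C/C1=C(C)C[C@@H](O[Al](C)C)[C@H](O[Si](C)(C)C(C)(C)C)C1(C)C | intermediate
28 | dimethylaluminium 3'-alkoxide of 29 | CC1=C(/C=C/C(C)=C/C=C/C(C)=C/C=C/C=C(C)/C=C/C=C(C)/C=C/C2=C(C)C[C@@H](O[Al](C)C)[C@H](O[Si](C)(C)C(C)(C)C)C2(C)C)C(C)(C)[C@@H](O[Si](C)(C)C(C)(C)C)[C@H](O[Si](CC)(CC)CC)C1 | intermediate
29 | all-E-(2R,3R,2'R,3'R)-2,2'-bis(tert-butyldimethylsilyloxy)-3-(triethylsilyloxy)-beta,beta-caroten-3'-ol | CC1=C(/C=C/C(C)=C/C=C/C(C)=C/C=C/C=C(C)/C=C/C=C(C)/C=C/C2=C(C)C[C@@H](O)[C@H](O[Si](C)(C)C(C)(C)C)C2(C)C)C(C)(C)[C@@H](O[Si](C)(C)C(C)(C)C)[C@H](O[Si](CC)(CC)CC)C1 | intermediate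
30 | 3'-hydrogen sulfate of 29 | CC1=C(/C=C/C(C)=C/C=C/C(C)=C/C=C/C=C(C)/C=C/C=C(C)/C=C/C2=C(C)C[C@@H](OS(=O)(=O)O)[C@H](O[Si](C)(C)C(C)(C)C)C2(C)C)C(C)(C)[C@@H](O[Si](C)(C)C(C)(C)C)[C@H](O[Si](CC)(CC)CC)C1 | intermediate
31 | CNP0229621.3, all-E-(2R,3R,2'R,3'R)-2,3,2'-trihydroxy-beta,beta-caroten-3'-yl hydrogen sulfate | CC1=C(/C=C/C(C)=C/C=C/C(C)=C/C=C/C=C(C)/C=C/C=C(C)/C=C/C2=C(C)C[C@@H](OS(=O)(=O)O)[C@H](O)C2(C)C)C(C)(C)[C@@H](O)[C@H](O)C1 | target

**Total step count:** 16.
**Longest linear sequence:** 12 steps (1, 2, 3, 4, 5, 6, 7, 10, 13, 14, 15, 16).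

**Steps most likely to fail**

1. **Step 14 (key step).**
   - What may go wrong: carbometalation may be slow or incomplete in the presence of the aluminium alkoxide. The alkenyl metal may be protodemetalated. Methyl instead of alkenyl may be transferred to palladium. Lewis acid or light may cause E/Z drift and decay of the polyenyl iodide.
   - Fallback: carbometalation and coupling are separated, and boron replaces aluminium and zinc. The fallback sets out from 17 and proceeds through 25 and 26 as in step 14. The alkenylalane is quenched with 2-methoxy-4,4,5,5-tetramethyl-1,3,2-dioxaborolane to give the O-aluminated ring B trienylboronate F1. Aqueous work-up gives the isolable ring B (E)-trienyl pinacolboronate F2, which can be purified and checked for geometry. A Suzuki-Miyaura coupling of F2 with 24 (Pd(OAc)2, SPhos, K3PO4, THF/H2O, 23 °C, dark) comes back to the route at 29.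

2. **Step 13.**
   - What may go wrong: the product iodide may couple a second time, the diiodide may decay under the Lewis acidic conditions, and three non-polar polyenes may prove hard to separate.
   - Fallback: the two chain ends are differentiated by oxidation level. The fallback sets out from 18. A Takai olefination with one equivalent of CHI3 gives (2E,4E,6E,8E)-9-iodo-2,7-dimethylnona-2,4,6,8-tetraenal F3, which differs strongly in polarity from 18 and 20. From 16, through 22, a quench with 2-methoxy-4,4,5,5-tetramethyl-1,3,2-dioxaborolane gives the ring A (E)-trienyl pinacolboronate F4. Suzuki-Miyaura coupling of F3 with F4 gives the ring A C25 aldehyde F5. A second Takai olefination (CrCl2, CHI3, THF, 0 °C) comes back to the route at 24.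

3. **Step 3.**
   - What may go wrong: oxygen transfer to the electron-poor diene may be slow, and facial selectivity may be insufficient.
   - Fallback: asymmetric catalysis is replaced by a resolution. The fallback sets out from 4. Plain mCPBA epoxidation (NaHCO3, CH2Cl2, 0 °C) gives the racemic 4,5-epoxide F6, and the hydrolysis of step 4 gives the racemic trans-diol F7. Burkholderia cepacia lipase with vinyl acetate in tert-butyl methyl ether should acetylate the allylic 4-OH of the (4R,5R)-enantiomer faster. This follows the empirical size rule for secondary alcohols, with CH(OH)CMe2 as the large side and the vinyl carbon as the medium side. The product is the (4R,5R)-4-acetate F8, which is separated from the untouched (4S,5S)-diol. Hydrolysis by the same lipase in pH 7 phosphate buffer comes back to the route at 6.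

**Further compounds**
F1 | step 14 | O-aluminated ring B (E)-trienyl pinacolboronate (not isolated) | CC1(C)OB(/C=C(C)/C=C/C2=C(C)C[C@@H](O[Al](C)C)[C@H](O[Si](C)(C)C(C)(C)C)C2(C)C)OC1(C)C
F2 | step 14 | ring B (E)-trienyl pinacolboronate, 3'-OH free, 2'-O-TBS | CC1(C)OB(/C=C(C)/C=C/C2=C(C)C[C@@H](O)[C@H](O[Si](C)(C)C(C)(C)C)C2(C)C)OC1(C)C
F3 | step 13 | (2E,4E,6E,8E)-9-iodo-2,7-dimethylnona-2,4,6,8-tetraenal | O=C/C(C)=C/C=C/C=C(C)/C=C/I
F4 | step 13 | ring A (E)-trienyl pinacolboronate, 3-O-TES, 2-O-TBS | CC1(C)OB(/C=C(C)/C=C/C2=C(C)C[C@@H](O[Si](CC)(CC)CC)[C@H](O[Si](C)(C)C(C)(C)C)C2(C)C)OC1(C)C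
F5 | step 13 | all-E-(2R,3R)-2-(tert-butyldimethylsilyloxy)-3-(triethylsilyloxy)-12'-apo-beta-caroten-12'-al | CC1=C(/C=C/C(C)=C/C=C/C(C)=C/C=C/C=C(C)/C=O)C(C)(C)[C@@H](O[Si](C)(C)C(C)(C)C)[C@H](O[Si](CC)(CC)CC)C1
F6 | step 3 | racemic 4,5-epoxy-2,6,6-trimethylcyclohex-2-en-1-one | CC1=C[C@@H]2O[C@@H]2C(C)(C)C1=O.CC1=C[C@H]2O[C@H]2C(C)(C)C1=O
F7 | step 3 | racemic trans-4,5-dihydroxy-2,6,6-trimethylcyclohex-2-en-1-one | CC1=C[C@@H](O)[C@H](O)C(C)(C)C1=O.CC1=C[C@H](O)[C@@H](O)C(C)(C)C1=O
F8 | step 3 | (4R,5R)-4-acetoxy-5-hydroxy-2,6,6-trimethylcyclohex-2-en-1-one | CC1=C[C@@H](OC(C)=O)[C@H](O)C(C)(C)C1=O
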